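**Retrosynthetic overview**

1. 15 ⇐ 13 ⇐ 12: the C15 acid comes from the primary alcohol; C13 (S) is set by hydroxyl-directed asymmetric hydrogenation of the E-allylic alcohol.
2. 12 ⇐ 11 ⇐ 9 + 10: the C13=C14 bond is made by Horner–Wadsworth–Emmons olefination of the methyl ketone.
3. 9 ⇐ 7 ⇐ 5: the 8(17)-methylene comes from anti-elimination of the 8α-alcohol; the ketone from excision of C14/C15 of the vinyl carbinol.
4. 5 ⇐ 4 ⇐ 1: key step, C18–O bond formation by threefold enzymatic C–H oxygenation of the equatorial 4α-methyl of sclareol, which also creates the C4 stereocentre.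
5. No ring is formed: rings A and B (C5, C9, C10) are taken intact from sclareol.

Assumption: the target is read as the 18-methyl ester of (13S)-labd-8(17)-ene-15,18-dioic acid, (4R,5R,9S,10R,13S), normal labdane series with CO2Me equatorial on the α face of C4; labdane numbering is used throughout.

**Route**

Step 1
Reactants: 1 (−)-sclareol
Product: 4 (13R)-8α,13-dihydroxylabd-14-en-18-oic acid, via 18-hydroxysclareol 2 (not isolated), via 18-oxosclareol 3 (not isolated)
Conditions: CYP720B4 (iron-protoporphyrin monooxygenase of Picea sitchensis) + NADPH–cytochrome P450 reductase as recombinant yeast microsomes, NADP+ (cat.), glucose dehydrogenase, D-glucose (3.5 equiv), O2 (air), K2HPO4/KH2PO4 buffer pH 7.5, 2-hydroxypropyl-β-cyclodextrin, 30 °C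
Reagents that add atoms: dioxygen, O=O
Why: Proposed new method: the tetravalent iron-oxo porphyrin radical cation of the enzyme abstracts a hydrogen atom from the equatorial 4α-methyl (C18) and returns hydroxyl by oxygen rebound three times in succession (alcohol, gem-diol/aldehyde, acid); its pocket is built for the 4,4,10-trimethyl-trans-decalin A/B unit that sclareol shares with the native abietadiene and isopimaradiene substrates, so the prochiral C4 is desymmetrised to the 4α-carboxyl (4R) of the resin acids; the closest known reaction is the same enzyme's three-step C18 oxidation of tricyclic abietane and pimarane olefins, alcohols and aldehydes, not yet shown on a bicyclic labdane diol.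

Step 2
Reactants: 4 (13R)-8α,13-dihydroxylabd-14-en-18-oic acid
Product: 5 methyl (13R)-8α,13-dihydroxylabd-14-en-18-oate
Conditions: MeI, K2CO3, DMF, rt
Reagents that add atoms: iodomethane, CI
Why: SN2 O-methylation of the hindered carboxylate, which needs no attack at the crowded carbonyl; the two tertiary alcohols are not alkylated by carbonate and no stereocentre is touched.

Step 3
Reactants: 5 methyl (13R)-8α,13-dihydroxylabd-14-en-18-oate
Product: 7 methyl 8α-hydroxy-13-oxo-14,15-dinorlabdan-18-oate, via tetrol ester 6 (not isolated)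
Conditions: OsO4 (2 mol %), NaIO4 (3.5 equiv), 2,6-lutidine, dioxane/H2O 3:1, rt
Reagents that add atoms: none
Why: Lemieux–Johnson oxidation: dihydroxylation of the only olefin gives a 13,14,15-triol unit that periodate cleaves twice (glycol cleavage), leaving C13 as the methyl ketone with its original oxygen and all stereocentres untouched.

Step 4
Reactants: 7 methyl 8α-hydroxy-13-oxo-14,15-dinorlabdan-18-oate
Product: 9 methyl 13-oxo-14,15-dinorlabd-8(17)-en-18-oate, via chlorosulfite ester 8 (not isolated)
Conditions: SOCl2 (1.5 equiv), pyridine, CH2Cl2, −78 °C; AgNO3-impregnated silica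
Reagents that add atoms: none
Why: Anti-periplanar E2 elimination of the equatorial 8α-chlorosulfite: no ring hydrogen is anti to the equatorial leaving group, only a hydrogen of the axial C17 methyl, so pyridine gives mainly the exocyclic 8(17)-olefin at low temperature, and the minor ring olefins are removed on the silver-loaded silica.

Step 5
Reactants: 9 methyl 13-oxo-14,15-dinorlabd-8(17)-en-18-oate; 10 triethyl phosphonoacetate
Product: 11 15-ethyl 18-methyl (13E)-labda-8(17),13-diene-15,18-dioate
Conditions: NaH, THF, 0 °C to 60 °C; E isomer separated on silica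
Reagents that add atoms: none
Why: Horner–Wadsworth–Emmons olefination of the methyl ketone gives the trisubstituted enoate with E predominance (about 5:1, ester trans to the long chain); the non-enolisable ester on quaternary C4 is inert.

Step 6
Reactants: 11 15-ethyl 18-methyl (13E)-labda-8(17),13-diene-15,18-dioate
Product: 12 methyl (13E)-15-hydroxylabda-8(17),13-dien-18-oate
Conditions: i-Bu2AlH (2.2 equiv), CH2Cl2, −78 °C
Reagents that add atoms: none
Why: Chemoselective 1,2-reduction of the unhindered conjugated ethyl ester by the aluminium hydride; the methyl ester on quaternary C4 reacts far more slowly at −78 °C and the E geometry is kept.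

Step 7
Reactants: 12 methyl (13E)-15-hydroxylabda-8(17),13-dien-18-oate
Product: 13 methyl (13S)-15-hydroxylabd-8(17)-en-18-oate
Conditions: H2 (100 atm), Ru(OAc)2[(R)-BINAP] (1 mol %; BINAP = 2,2'-bis(diphenylphosphino)-1,1'-binaphthyl), MeOH/H2O 95:5, 20 °C
Reagents that add atoms: none
Why: Noyori hydroxyl-directed asymmetric hydrogenation: 12 is a geraniol homologue, and the (R)-BINAP complex that converts geraniol into (S)-citronellol adds H2 to the same face here, setting 13S under catalyst control; the 8(17)-methylene has no directing group and is not reduced by this carboxylate complex.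

Step 8
Reactants: 13 methyl (13S)-15-hydroxylabd-8(17)-en-18-oate
Product: 15 (13S)-18-methoxy-18-oxolabd-8(17)-en-15-oic acid (target), via aldehyde 14 (not isolated)
Conditions: TEMPO (2,2,6,6-tetramethylpiperidin-1-oxyl, 20 mol %), PhI(OAc)2 (2.2 equiv), MeCN/H2O 1:1, rt
Reagents that add atoms: water, O
Why: Oxoammonium (nitroxyl/PhI(OAc)2) oxidation takes the primary alcohol to the aldehyde and, through its hydrate, to the acid; the olefin, the hindered methyl ester and the β-stereocentre C13 are not affected.

**Compound list**

All labdanes below keep the sclareol ring fusion (5α-H, 9α-H, 10β-CH3; side chain 9β).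

1 | (−)-sclareol, (13R)-labd-14-ene-8α,13-diol | C[C@@]1(O)CC[C@@H]2[C@](C)(CCCC2(C)C)[C@H]1CC[C@@](C)(O)C=C | starting material
2 | 18-hydroxysclareol, (4R,13R)-labd-14-ene-8α,13,18-triol (4α-CH2OH) | C[C@@]1(O)CC[C@@H]2[C@](C)(CCC[C@@]2(C)CO)[C@H]1CC[C@@](C)(O)C=C | intermediate
3 | 18-oxosclareol, (4R,13R)-8α,13-dihydroxylabd-14-en-18-al | C[C@@]1(O)CC[C@@H]2[C@](C)(CCC[C@@]2(C)C=O)[C@H]1CC[C@@](C)(O)C=C | intermediate
4 | (4R,13R)-8α,13-dihydroxylabd-14-en-18-oic acid (4α-CO2H) | C[C@@]1(O)CC[C@@H]2[C@](C)(CCC[C@@]2(C)C(=O)O)[C@H]1CC[C@@](C)(O)C=C | intermediate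
5 | methyl (4R,13R)-8α,13-dihydroxylabd-14-en-18-oate | C[C@@]1(O)CC[C@@H]2[C@](C)(CCC[C@@]2(C)C(=O)OC)[C@H]1CC[C@@](C)(O)C=C | intermediate
6 | methyl (4R,13R)-8α,13,14,15-tetrahydroxylabdan-18-oate (both C14 epimers) | C[C@@]1(O)CC[C@@H]2[C@](C)(CCC[C@@]2(C)C(=O)OC)[C@H]1CC[C@@](C)(O)C(O)CO | intermediate
7 | methyl (4R)-8α-hydroxy-13-oxo-14,15-dinorlabdan-18-oate | C[C@@]1(O)CC[C@@H]2[C@](C)(CCC[C@@]2(C)C(=O)OC)[C@H]1CCC(C)=O | intermediate
8 | methyl (4R)-8α-(chlorosulfinyloxy)-13-oxo-14,15-dinorlabdan-18-oate | C[C@@]1(OS(=O)Cl)CC[C@@H]2[C@](C)(CCC[C@@]2(C)C(=O)OC)[C@H]1CCC(C)=O | intermediate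
9 | methyl (4R)-13-oxo-14,15-dinorlabd-8(17)-en-18-oate | C=C1CC[C@@H]2[C@](C)(CCC[C@@]2(C)C(=O)OC)[C@H]1CCC(C)=O | intermediate
10 | triethyl phosphonoacetate | CCOC(=O)CP(=O)(OCC)OCC | starting material
11 | 15-ethyl 18-methyl (4R,13E)-labda-8(17),13-diene-15,18-dioate | C=C1CC[C@@H]2[C@](C)(CCC[C@@]2(C)C(=O)OC)[C@H]1CC/C(C)=C/C(=O)OCC | intermediate
12 | methyl (4R,13E)-15-hydroxylabda-8(17),13-dien-18-oate | C=C1CC[C@@H]2[C@](C)(CCC[C@@]2(C)C(=O)OC)[C@H]1CC/C(C)=C/CO | intermediate
13 | methyl (4R,13S)-15-hydroxylabd-8(17)-en-18-oate | C=C1CC[C@@H]2[C@](C)(CCC[C@@]2(C)C(=O)OC)[C@H]1CC[C@H](C)CCO | intermediate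
14 | methyl (4R,13S)-15-oxolabd-8(17)-en-18-oate | C=C1CC[C@@H]2[C@](C)(CCC[C@@]2(C)C(=O)OC)[C@H]1CC[C@H](C)CC=O | intermediate
15 | (4R,5R,9S,10R,13S)-18-methoxy-18-oxolabd-8(17)-en-15-oic acid | C=C1CC[C@@H]2[C@](C)(CCC[C@@]2(C)C(=O)OC)[C@H]1CC[C@H](C)CC(=O)O | target

**Step count and risks**

Total step count: 8. Longest linear sequence: 8 steps (1 to 15).

Step 1 (the proposed new step). The enzyme may bind the diol poorly, stop at the alcohol, or hydroxylate elsewhere in ring A. The fallback uses known chemistry and sets out from 1. Whole-cell cultures of Mucor plumbeus or a Cunninghamella strain, for which 18-hydroxylation of sclareol is a documented metabolic reaction, give 18-hydroxysclareol 2, this time isolated by chromatography from the ring-A regioisomers. The neopentyl primary alcohol is then oxidised with PhI(OAc)2 and catalytic AZADO (2-azaadamantane N-oxyl) in MeCN/H2O, through 3, to the acid; the tertiary alcohols and the vinyl group do not react. The fallback comes back to the route at 4 and makes no compound outside the list (F0).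

Step 4. Ionisation can compete with the E2 path and give the 7-ene and 8(9)-ene, and the hemiketal form of 7 can lose water to a cyclic enol ether. The fallback sets out from 7 and uses the ring olefin instead of discarding it. Elimination run warm with POCl3 in pyridine gives mainly methyl 13-oxo-14,15-dinorlabd-7-en-18-oate F1. This is then moved to the exocyclic position by photochemical contra-thermodynamic positional isomerisation: (n-Bu4N)4W10O32 abstracts an allylic hydrogen under 390 nm light and Co(dmgH)2(py)Cl returns it at the ring carbon, in MeCN. The fallback comes back at 9.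

Step 7. The long hydrophobic substrate may give incomplete facial control, and partial reduction or migration of the 8(17)-olefin is possible; the selectivity of step 6 feeds into the same risk. The fallback sets out from 11 and stays at the ester oxidation level. Asymmetric 1,4-reduction with CuH (from Cu(OAc)2, a SEGPHOS-type bisphosphine and polymethylhydrosiloxane with t-BuOH in toluene) gives 15-ethyl 18-methyl (13S)-labd-8(17)-ene-15,18-dioate F2; the ligand antipode is fixed beforehand on ethyl geranate against ethyl (S)-citronellate. LiOH in THF/H2O at rt then hydrolyses only the unhindered ethyl ester, and the ester on quaternary C4 stays. The fallback comes back at 15.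

**Further compounds**

F0 | step 1 | none | none
F1 | step 4 | methyl (4R)-13-oxo-14,15-dinorlabd-7-en-18-oate | CC1=CC[C@@H]2[C@](C)(CCC[C@@]2(C)C(=O)OC)[C@H]1CCC(C)=O
F2 | step 7 | 15-ethyl 18-methyl (4R,13S)-labd-8(17)-ene-15,18-dioate | C=C1CC[C@@H]2[C@](C)(CCC[C@@]2(C)C(=O)OC)[C@H]1CC[C@H](C)CC(=O)OCC
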